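The target is what you want from these flasks, but it does not stay: in the larch run it fell from 82.6% to 59.8% after starting material had reached 0%. You want to know when it loses the lead to its isomer.

in all of them: initiator 45 mM
- larch: starting material 0.30 M; coupling partner 0.63 M; run made earlier
- cedar: starting material 0.30 M; coupling partner 0.99 M; run made earlier
- elm: starting material 0.45 M; coupling partner 0.45 M; run made earlier
- zeta: starting material 0.30 M; coupling partner 0.450 M; time 3.0 h
- gamma: starting material 0.30 M; coupling partner 0.450 M; time 6.0 h
- eta: starting material 0.30 M; coupling partner 0.450 M; time 12 h

| run | time / h | side product / % | isomer of the product / % | starting material / % | target / % | first chain carrier / % |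
|---|---|---|---|---|---|---|
| larch | 0.200 | 2.9 | 1.9 | 62.7 | 34.8 | 0 |
| larch | 0.333 | 5.3 | 1.8 | 39.9 | 53.3 | 0.4 |
| larch | 0.500 | 7.5 | 3.0 | 16.6 | 72.9 | 0 |
| larch | 0.833 | 8.3 | 8.4 | 0 | 82.6 | 0 |
| larch | 1.33 | 8.5 | 16.3 | 0.7 | 75.7 | 0.1 |
| larch | 2.50 | 7.9 | 31.8 | 0 | 59.8 | 0 |
| cedar | 0.200 | 3.1 | 1.3 | 40.4 | 54.8 | 0 |
| cedar | 0.333 | 4.8 | 2.6 | 7.9 | 84.4 | 0 |
| cedar | 0.500 | 5.2 | 6.0 | 0 | 88.5 | 0.7 |
| cedar | 0.833 | 4.3 | 11.6 | 0 | 82.8 | 0 |
| cedar | 1.33 | 5.1 | 18.2 | 0.1 | 74.7 | 0 |
| cedar | 2.50 | 4.5 | 33.4 | 0 | 61.1 | 0 |
| elm | 0.200 | 2.4 | 0.7 | 81.9 | 16.2 | 0.5 |
| elm | 0.667 | 12.2 | 2.3 | 46.4 | 38.0 | 0.8 |
| elm | 1.00 | 19.8 | 6.3 | 28.6 | 46.4 | 0 |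
| elm | 1.50 | 24.9 | 10.4 | 10.9 | 52.7 | 0 |
| elm | 2.50 | 27.3 | 20.8 | 0 | 52.2 | 0 |

(each reading ± 0.5 percentage points)

- in percentages every species weighs as the starting material in it: one ended chains or side product counts as two
- steps thought possible: starting material + target -> side product; starting material + second chain carrier -> by-product + first chain carrier; initiator -> 2 initiating radical; starting material + initiating radical -> capped initiator + first chain carrier; 2 first chain carrier -> ended chains; target <-> isomer of the product; coupling partner + first chain carrier -> target + second chain carrier

* which of these there is most of at the end, counted by the starting material in it, zeta (isomer of the product / side product / starting material / target / first chain carrier)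
* which of these there is most of at the end, counted by the starting material in it, gamma (isomer of the product / side product / starting material / target / first chain carrier)
* which of these there is most of at the end, counted by the starting material in it, eta (isomer of the product / side product / starting material / target / first chain carrier)
* final amount of the leader among these, as a percentage of the starting material charged, in zeta
* final amount of the leader among these, as a percentage of the starting material charged, in gamma
* final amount of the leader among these, as a percentage of the starting material charged, in eta

Build the flask one process at a time, and take the main step first: first chain carrier and coupling partner make target, and starting material restores the carrier. The first reading gives a loss of starting material, divided by the partner charged, of 0.903 h⁻¹ in cedar and 0.905 h⁻¹ in elm, although their charges differ. I therefore treat the partner as decaying in a pseudo-first-order way, with starting material following it one for one. With the charge of zeta, this reckoning puts the point where half of the starting material has reacted at 0.449 h, and I take that as the average birth time of the target.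

Now add the side product. At 1.33 h it read 8.5% in larch and 5.1% in cedar, less with more partner and the same charge of starting material. Scaling larch inversely with the partner charge gives 5.41% for cedar, close to that reading, and 11.9% for the new charge. By my reckoning that leaves a pool of 88.1% for target and isomer together.

Last comes the isomerisation. The larch decline reads as a one-way constant of 0.194 h⁻¹, and in my reckoning the target then falls exponentially from the pool, starting at the birth time. Join the two ends and you get the crossing time, the moment target and isomer stand equal: the birth time plus ln(2) over that constant, 4.03 h.

Zeta is read before it, so I expect target at 53.7%. Gamma and eta are read after it, so I expect isomer at 58.1% and 78.7%. I counted no way back, so distrust my eta figure.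

The forecast names target at 53.5% for zeta, isomer of the product at 54.5% for gamma and isomer of the product at 70% for eta, lower than mine there, and calls that last figure “uncertain because of the reverse step”.

The flasks give target at 53.5% in zeta, isomer of the product at 56.5% in gamma and isomer of the product at 75.3% in eta, which is 5.3 percentage points above the forecast and below my figure.

    starting material + target → side product (k = 4.10 × 10⁻⁴ L mol⁻¹ s⁻¹)
    starting material + second chain carrier → by-product + first chain carrier (k = 2900 L mol⁻¹ s⁻¹)
    initiator → 2 initiating radical (k = 2.10 × 10⁻⁶ s⁻¹)
    starting material + initiating radical → capped initiator + first chain carrier (k = 3.20 × 10⁵ L mol⁻¹ s⁻¹)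
    2 first chain carrier → ended chains (k = 3.00 × 10⁸ L mol⁻¹ s⁻¹)
    target ⇌ isomer of the product (K = 19.0, k = 5.40 × 10⁻⁵ s⁻¹)
    coupling partner + first chain carrier → target + second chain carrier (k = 15000 L mol⁻¹ s⁻¹)

In gamma the forward step by itself gives the target a half-life of 3.6 h, shorter than the 6.0 h of the run. Starting material stands at 0% by then, and target at 31.0%. My reckoned crossing at 4.03 h falls between zeta, with 53.5% of target against 33.9% of isomer, and gamma. The neighbour, gamma's flask read at 2.5 h, lies before that reckoned crossing, and there target leads with 58.8% against 28.6% of isomer.

The data stem from a simulated flask with constants of no real substance, and the scatter is random.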